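**Plan**
- Retrosynthesis (eremophilane numbering: ring A = C1–C5 and C10, ring B = C5–C10, C11 on C7): the C3 trienoate is cut first; ring B is then opened at C7–C8 together with the C11–CH3 bond; C8–C9 is cut to a C10 carbaldehyde plus a vinyl unit; the formyl carbon is cut back to a ring-A ketone; C5–C6 and C4–CH3 are cut back to a 4-alkoxy-2-methylcyclohexenone.
- Enabling feature: the tetrasubstituted C7=C11 alkene beside the C8 carbonyl and the C9 carbinol of ring B corresponds to a but-2-ynyl arm on C5 and an α-silyloxy aldehyde arm on C10 of ring A, with one C11 methyl supplied by ZnMe2.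
- Forward: ring A comes from 4-methoxy-3-methylphenol, the two arms are attached, ring B is closed by the nickel step, and the trienoic acid (two steps from (E)-non-3-en-2-one) is joined last.
- Stereochemistry: C3 from a CBS reduction; C4 and C5 by 1,2-induction in a cuprate addition–enolate alkylation; C10 by equilibration to the equatorial aldehyde; C9 by Felkin–Anh vinyl addition; C8 is transient; the triene is set all-E by olefination and equilibration.

Key step: step 10

Remark: the C8 carbinol of 16 is written as the epimer anti to the C9 silyl ether; its configuration is removed in step 11, so either epimer serves. PMB = 4-methoxybenzyl, TBS = tert-butyldimethylsilyl.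

**Step 1**
Reactants: 1 4-methoxy-3-methylphenol
Product: 2 4,4-dimethoxy-3-methylcyclohexa-2,5-dien-1-one
Conditions: PhI(OAc)2, MeOH, 0 °C
Reagents that add atoms: methanol, CO
Why: Oxidative dearomatisation of a para-methoxyphenol by the hypervalent iodine reagent, with methanol trapping the cation at C4, should give the quinone monoketal.

**Step 2**
Reactants: 2 4,4-dimethoxy-3-methylcyclohexa-2,5-dien-1-one
Product: 3 4,4-dimethoxy-3-methylcyclohex-2-en-1-one
Conditions: H2 (1 atm), RhCl(PPh3)3 (5 mol%), toluene, rt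
Reagents that add atoms: none
Why: Homogeneous hydrogenation with RhCl(PPh3)3 should saturate only the unhindered disubstituted enone alkene and leave the methyl-bearing trisubstituted one, as in the selective 1,2-reduction of steroidal 1,4-dien-3-ones.

**Step 3**
Reactants: 3 4,4-dimethoxy-3-methylcyclohex-2-en-1-one
Product: 4 (1R)-4,4-dimethoxy-3-methylcyclohex-2-en-1-ol
Conditions: (S)-Me-CBS [(S)-1-methyl-3,3-diphenyltetrahydro-1H,3H-pyrrolo[1,2-c][1,3,2]oxazaborole] (10 mol%), catecholborane, toluene, −78 °C; MeOH, then aq. NaOH work-up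
Reagents that add atoms: none
Why: Corey–Bakshi–Shibata reduction in which the alkenyl carbon acts as the large group, so that the (S)-catalyst should deliver hydride to the face that gives the 1R carbinol (the future C3).

**Step 4**
Reactants: 4 (1R)-4,4-dimethoxy-3-methylcyclohex-2-en-1-ol
Product: 6 (4R)-4-[(4-methoxybenzyl)oxy]-2-methylcyclohex-2-en-1-one, via ketal ether 5 (not isolated)
Conditions: NaH, 4-methoxybenzyl chloride, Bu4NI (cat.), THF/DMF, 0 °C to rt; then 1 M HCl, THF, 0 °C
Reagents that add atoms: 4-methoxybenzyl chloride, COc1ccc(CCl)cc1; water, O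
Why: Williamson etherification of the allylic alkoxide followed by mild acid hydrolysis of the labile allylic dimethyl ketal should unmask the ketone next to the methyl-bearing alkene carbon without touching the carbinol stereocentre.

**Step 5**
Reactants: 6 (4R)-4-[(4-methoxybenzyl)oxy]-2-methylcyclohex-2-en-1-one; 7 1-bromobut-2-yne
Product: 9 (2R,3R,4R)-2-(but-2-yn-1-yl)-4-[(4-methoxybenzyl)oxy]-2,3-dimethylcyclohexan-1-one, via lithium enolate 8 (not isolated)
Conditions: MeLi (2 equiv), CuI, Et2O, 0 °C; then 6, −78 to −30 °C; then 7, HMPA, THF, −30 °C to rt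
Reagents that add atoms: lithium dimethylcuprate, [Li+].C[Cu-]C
Why: Conjugate addition of the Gilman cuprate to the γ-alkoxy enone should occur anti to the C3 ether (sets C4), and the regiospecific enolate should be C-alkylated by the propargylic bromide anti to the new vicinal methyl (sets the quaternary C5 with its methyl cis to the C4 methyl), a conjugate addition–enolate alkylation sequence.

**Step 6**
Reactants: 9 (2R,3R,4R)-2-(but-2-yn-1-yl)-4-[(4-methoxybenzyl)oxy]-2,3-dimethylcyclohexan-1-one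
Product: 11 (1R,2R,3R,4R)-2-(but-2-yn-1-yl)-4-[(4-methoxybenzyl)oxy]-2,3-dimethylcyclohexane-1-carbaldehyde, via enol ether 10 (not isolated)
Conditions: MeOCH2PPh3Cl, KN(SiMe3)2, THF, 0 to 50 °C; then 2 M HCl, THF, rt; then K2CO3, MeOH, rt
Reagents that add atoms: (methoxymethyl)triphenylphosphonium chloride, [Cl-].COC[P+](c1ccccc1)(c1ccccc1)c1ccccc1; water, O
Why: Wittig methoxymethylenation of the ketone (enolisable only toward C1) and hydrolysis of the enol ether should give the homologous aldehyde, and both axial protonation anti to the axial C5 methyl and base equilibration should favour the equatorial formyl group, which places C10 cis to the C5 methyl and trans to the butynyl arm.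

**Step 7**
Reactants: 11 (1R,2R,3R,4R)-2-(but-2-yn-1-yl)-4-[(4-methoxybenzyl)oxy]-2,3-dimethylcyclohexane-1-carbaldehyde
Product: 12 (1R)-1-[(1R,2R,3R,4R)-2-(but-2-yn-1-yl)-4-[(4-methoxybenzyl)oxy]-2,3-dimethylcyclohexyl]prop-2-en-1-ol
Conditions: CH2=CHMgBr, THF, −78 °C
Reagents that add atoms: vinylmagnesium bromide, C=C[Mg]Br
Why: Grignard addition under Felkin–Anh control, with the quaternary C5 anti to the incoming nucleophile and the trajectory passing the C10 hydrogen, should set the carbinol (the future C9) in the configuration of the target.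

**Step 8**
Reactants: 12 (1R)-1-[(1R,2R,3R,4R)-2-(but-2-yn-1-yl)-4-[(4-methoxybenzyl)oxy]-2,3-dimethylcyclohexyl]prop-2-en-1-ol
Product: 13 tert-butyl({(1R)-1-[(1R,2R,3R,4R)-2-(but-2-yn-1-yl)-4-[(4-methoxybenzyl)oxy]-2,3-dimethylcyclohexyl]prop-2-en-1-yl}oxy)dimethylsilane
Conditions: TBSOTf, 2,6-lutidine, CH2Cl2, −78 to 0 °C
Reagents that add atoms: tert-butyldimethylsilyl triflate, CC(C)(C)[Si](C)(C)OS(=O)(=O)C(F)(F)F
Why: Silylation with the silyl triflate and a hindered pyridine base is the standard way to protect a hindered secondary allylic alcohol.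

**Step 9**
Reactants: 13 tert-butyl({(1R)-1-[(1R,2R,3R,4R)-2-(but-2-yn-1-yl)-4-[(4-methoxybenzyl)oxy]-2,3-dimethylcyclohexyl]prop-2-en-1-yl}oxy)dimethylsilane
Product: 14 (2S)-2-[(1R,2R,3R,4R)-2-(but-2-yn-1-yl)-4-[(4-methoxybenzyl)oxy]-2,3-dimethylcyclohexyl]-2-[(tert-butyldimethylsilyl)oxy]acetaldehyde
Conditions: OsO4 (2 mol%), NaIO4, 2,6-lutidine, dioxane/H2O, rt
Reagents that add atoms: osmium tetroxide, O=[Os](=O)(=O)=O (reoxidised by sodium periodate, [Na+].[O-]I(=O)(=O)=O)
Why: Lemieux–Johnson cleavage, in which osmylation is far faster at the monosubstituted alkene than at the internal alkyne and the buffered medium should keep the α-silyloxy aldehyde from epimerising at C9.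

**Step 10**
Reactants: 14 (2S)-2-[(1R,2R,3R,4R)-2-(but-2-yn-1-yl)-4-[(4-methoxybenzyl)oxy]-2,3-dimethylcyclohexyl]-2-[(tert-butyldimethylsilyl)oxy]acetaldehyde; 15 dimethylzinc
Product: 16 (3R,4R,5R,8S,9S,10R)-9-[(tert-butyldimethylsilyl)oxy]-3-[(4-methoxybenzyl)oxy]eremophil-7(11)-en-8-ol
Conditions: Ni(cod)2 (10 mol%), 15 (3 equiv), THF, 0 °C, slow addition of 14; aq. NH4Cl work-up
Reagents that add atoms: none
Why: Zerovalent nickel binds the C7≡C11 alkyne and the C8 aldehyde and couples them oxidatively to an oxanickelacyclopentene of divalent nickel, which forms C7–C8; transmetalation with ZnMe2 and reductive elimination then form C11–CH3 and return zerovalent nickel. The closest known reaction is the nickel-catalysed alkylative cyclisation of ynals with diorganozincs to cycloalkanols bearing an exocyclic alkene, for which six-membered rings are documented though less common than five-membered ones. Ring B closes in the six-membered exo-dig mode, C7 becoming a ring atom and C11 staying exocyclic, and the trans ring fusion follows from the diequatorial C6 and C9 arms on ring A. The one new stereocentre, C8, should be set anti to the adjacent C9 silyl ether (in a chair-like nickelacycle with the C9 substituent equatorial), and it is erased in step 11. The step needs regioselectivity (C7, not C11, bonding to C8), which the tether length secures because bonding at C11 would require a seven-membered ring, and alkyl transfer rather than reduction or direct addition, which is secured by a methyl group without β-hydrogens, phosphine-free conditions and the inertness of ZnMe2 toward aldehydes without nickel. The geometry at C11 is of no concern because it ends with two methyl groups, so the tetrasubstituted alkene is made under neutral conditions without enolising a ketone next to C9.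

**Step 11**
Reactants: 16 (3R,4R,5R,8S,9S,10R)-9-[(tert-butyldimethylsilyl)oxy]-3-[(4-methoxybenzyl)oxy]eremophil-7(11)-en-8-ol
Product: 17 (3R,4R,5R,9S,10R)-9-[(tert-butyldimethylsilyl)oxy]-3-[(4-methoxybenzyl)oxy]eremophil-7(11)-en-8-one
Conditions: Dess–Martin periodinane, NaHCO3, CH2Cl2, 0 °C to rt
Reagents that add atoms: none
Why: Dess–Martin oxidation of the allylic alcohol under buffered conditions should give the α-isopropylidene ketone without enolisation toward C9.

**Step 12**
Reactants: 17 (3R,4R,5R,9S,10R)-9-[(tert-butyldimethylsilyl)oxy]-3-[(4-methoxybenzyl)oxy]eremophil-7(11)-en-8-one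
Product: 18 (3R,4R,5R,9S,10R)-9-[(tert-butyldimethylsilyl)oxy]-3-hydroxyeremophil-7(11)-en-8-one
Conditions: DDQ, CH2Cl2/pH 7 buffer, 0 °C
Reagents that add atoms: none
Why: Oxidative cleavage of the electron-rich PMB ether by DDQ, with hydrolysis of the resulting oxocarbenium ion, should free the C3 hydroxyl while the silyl ether and the electron-poor enone stay inert.

**Step 13**
Reactants: 19 (E)-non-3-en-2-one
Product: 20 ethyl (2E,4E,6E)-5-methyldodeca-2,4,6-trienoate
Conditions: triethyl 4-phosphonocrotonate, LiN(SiMe3)2, THF, −78 to 0 °C; then I2 (cat.), CH2Cl2, daylight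
Reagents that add atoms: triethyl 4-phosphonocrotonate, CCOC(=O)/C=C/CP(=O)(OCC)OCC
Why: Vinylogous Horner–Wadsworth–Emmons olefination of the methyl ketone builds C4=C5 and brings in the (2E)-enoate; the 4E isomer should predominate and iodine-catalysed equilibration should converge residual 4Z material to the all-E triene.

**Step 14**
Reactants: 20 ethyl (2E,4E,6E)-5-methyldodeca-2,4,6-trienoate
Product: 21 (2E,4E,6E)-5-methyldodeca-2,4,6-trienoic acid
Conditions: LiOH, THF/MeOH/H2O, rt; then 1 M HCl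
Reagents that add atoms: lithium hydroxide, [Li+].[OH-]
Why: Saponification of the ethyl ester by acyl–oxygen cleavage leaves the triene geometry untouched, and the all-E acid should be purifiable by crystallisation.

**Step 15**
Reactants: 18 (3R,4R,5R,9S,10R)-9-[(tert-butyldimethylsilyl)oxy]-3-hydroxyeremophil-7(11)-en-8-one; 21 (2E,4E,6E)-5-methyldodeca-2,4,6-trienoic acid
Product: 23 (3R,4R,5R,9S,10R)-9-[(tert-butyldimethylsilyl)oxy]-8-oxoeremophil-7(11)-en-3-yl (2E,4E,6E)-5-methyldodeca-2,4,6-trienoate, via mixed anhydride 22 (not isolated)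
Conditions: 21, 2,4,6-trichlorobenzoyl chloride, Et3N, toluene, rt; then 18, DMAP, toluene, rt
Reagents that add atoms: none
Why: Yamaguchi esterification, in which DMAP attacks the less hindered trienoyl carbonyl of the mixed anhydride and the acylpyridinium acylates the equatorial C3 alcohol with retention at C3.

**Step 16**
Reactants: 23 (3R,4R,5R,9S,10R)-9-[(tert-butyldimethylsilyl)oxy]-8-oxoeremophil-7(11)-en-3-yl (2E,4E,6E)-5-methyldodeca-2,4,6-trienoate
Product: 24 (3R,4R,5R,9S,10R)-9-hydroxy-8-oxoeremophil-7(11)-en-3-yl (2E,4E,6E)-5-methyldodeca-2,4,6-trienoate (CNP0211657.1)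
Conditions: HF·pyridine, pyridine, THF, 0 °C to rt
Reagents that add atoms: none
Why: Fluoride-mediated desilylation under buffered, base-free conditions should free the C9 hydroxyl without epimerising or transposing the acyloin and without touching the trienoate.

**Compound list**
1 | 4-methoxy-3-methylphenol | COc1ccc(O)cc1C | starting material
2 | 4,4-dimethoxy-3-methylcyclohexa-2,5-dien-1-one | COC1(OC)C=CC(=O)C=C1C | intermediate
3 | 4,4-dimethoxy-3-methylcyclohex-2-en-1-one | COC1(OC)CCC(=O)C=C1C | intermediate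
4 | (1R)-4,4-dimethoxy-3-methylcyclohex-2-en-1-ol | O[C@@H]1CCC(OC)(OC)C(C)=C1 | intermediate
5 | 1-({[(1R)-4,4-dimethoxy-3-methylcyclohex-2-en-1-yl]oxy}methyl)-4-methoxybenzene | COc1ccc(CO[C@@H]2CCC(OC)(OC)C(C)=C2)cc1 | intermediate (not isolated)
6 | (4R)-4-[(4-methoxybenzyl)oxy]-2-methylcyclohex-2-en-1-one | COc1ccc(CO[C@@H]2CCC(=O)C(C)=C2)cc1 | intermediate
7 | 1-bromobut-2-yne | CC#CCBr | starting material
8 | lithium (3R,4R)-4-[(4-methoxybenzyl)oxy]-2,3-dimethylcyclohex-1-en-1-olate | [Li+].COc1ccc(CO[C@@H]2CCC([O-])=C(C)[C@H]2C)cc1 | intermediate (not isolated)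
9 | (2R,3R,4R)-2-(but-2-yn-1-yl)-4-[(4-methoxybenzyl)oxy]-2,3-dimethylcyclohexan-1-one | COc1ccc(CO[C@@H]2CCC(=O)[C@](C)(CC#CC)[C@H]2C)cc1 | intermediate
10 | 1-({[(1R,2R,3R)-3-(but-2-yn-1-yl)-4-(methoxymethylidene)-2,3-dimethylcyclohexyl]oxy}methyl)-4-methoxybenzene (E/Z mixture) | COc1ccc(CO[C@@H]2CCC(=COC)[C@](C)(CC#CC)[C@H]2C)cc1 | intermediate (not isolated)
11 | (1R,2R,3R,4R)-2-(but-2-yn-1-yl)-4-[(4-methoxybenzyl)oxy]-2,3-dimethylcyclohexane-1-carbaldehyde | COc1ccc(CO[C@@H]2CC[C@@H](C=O)[C@](C)(CC#CC)[C@H]2C)cc1 | intermediate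
12 | (1R)-1-[(1R,2R,3R,4R)-2-(but-2-yn-1-yl)-4-[(4-methoxybenzyl)oxy]-2,3-dimethylcyclohexyl]prop-2-en-1-ol | COc1ccc(CO[C@@H]2CC[C@@H]([C@H](O)C=C)[C@](C)(CC#CC)[C@H]2C)cc1 | intermediate
13 | tert-butyl({(1R)-1-[(1R,2R,3R,4R)-2-(but-2-yn-1-yl)-4-[(4-methoxybenzyl)oxy]-2,3-dimethylcyclohexyl]prop-2-en-1-yl}oxy)dimethylsilane | COc1ccc(CO[C@@H]2CC[C@@H]([C@H](O[Si](C)(C)C(C)(C)C)C=C)[C@](C)(CC#CC)[C@H]2C)cc1 | intermediate
14 | (2S)-2-[(1R,2R,3R,4R)-2-(but-2-yn-1-yl)-4-[(4-methoxybenzyl)oxy]-2,3-dimethylcyclohexyl]-2-[(tert-butyldimethylsilyl)oxy]acetaldehyde | COc1ccc(CO[C@@H]2CC[C@@H]([C@H](O[Si](C)(C)C(C)(C)C)C=O)[C@](C)(CC#CC)[C@H]2C)cc1 | intermediate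
15 | dimethylzinc | C[Zn]C | starting material
16 | (3R,4R,5R,8S,9S,10R)-9-[(tert-butyldimethylsilyl)oxy]-3-[(4-methoxybenzyl)oxy]eremophil-7(11)-en-8-ol | COc1ccc(CO[C@@H]2CC[C@H]3[C@H](O[Si](C)(C)C(C)(C)C)[C@@H](O)C(=C(C)C)C[C@]3(C)[C@H]2C)cc1 | intermediate
17 | (3R,4R,5R,9S,10R)-9-[(tert-butyldimethylsilyl)oxy]-3-[(4-methoxybenzyl)oxy]eremophil-7(11)-en-8-one | COc1ccc(CO[C@@H]2CC[C@H]3[C@H](O[Si](C)(C)C(C)(C)C)C(=O)C(=C(C)C)C[C@]3(C)[C@H]2C)cc1 | intermediate
18 | (3R,4R,5R,9S,10R)-9-[(tert-butyldimethylsilyl)oxy]-3-hydroxyeremophil-7(11)-en-8-one | O[C@@H]1CC[C@H]2[C@H](O[Si](C)(C)C(C)(C)C)C(=O)C(=C(C)C)C[C@]2(C)[C@H]1C | intermediate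
19 | (E)-non-3-en-2-one | CCCCC/C=C/C(C)=O | starting material
20 | ethyl (2E,4E,6E)-5-methyldodeca-2,4,6-trienoate | CCCCC/C=C/C(C)=C/C=C/C(=O)OCC | intermediate
21 | (2E,4E,6E)-5-methyldodeca-2,4,6-trienoic acid | CCCCC/C=C/C(C)=C/C=C/C(=O)O | intermediate
22 | (2E,4E,6E)-5-methyldodeca-2,4,6-trienoic 2,4,6-trichlorobenzoic anhydride | CCCCC/C=C/C(C)=C/C=C/C(=O)OC(=O)c1c(Cl)cc(Cl)cc1Cl | intermediate (not isolated)
23 | (3R,4R,5R,9S,10R)-9-[(tert-butyldimethylsilyl)oxy]-8-oxoeremophil-7(11)-en-3-yl (2E,4E,6E)-5-methyldodeca-2,4,6-trienoate | CCCCC/C=C/C(C)=C/C=C/C(=O)O[C@@H]1CC[C@H]2[C@H](O[Si](C)(C)C(C)(C)C)C(=O)C(=C(C)C)C[C@]2(C)[C@H]1C | intermediate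
24 | (3R,4R,5R,9S,10R)-9-hydroxy-8-oxoeremophil-7(11)-en-3-yl (2E,4E,6E)-5-methyldodeca-2,4,6-trienoate | CCCCC/C=C/C(C)=C/C=C/C(=O)O[C@@H]1CC[C@H]2[C@H](O)C(=O)C(=C(C)C)C[C@]2(C)[C@H]1C | target

**Step count**
Total: 16 steps. Longest linear sequence: 14 steps (steps 1–12, 15, 16); steps 13 and 14 make the acid side branch.

**Steps most likely to fail**

1. Step 10. Oxidative cyclisation to the six-membered nickelacycle may be too slow at the hindered α-silyloxy aldehyde, so that alkyne oligomerisation or uncyclised methyl transfer to the aldehyde takes over. The fallback closes the same C7–C8 bond by an intramolecular Nozaki–Hiyama–Kishi reaction of an alkenyl iodide that already carries both C11 methyls; it sets out from 6 and comes back at 16. 3-Methylbut-2-enal would be α-iodinated (I2, DMAP, K2CO3, aqueous THF) to 2-iodo-3-methylbut-2-enal F1, reduced (NaBH4, CeCl3, MeOH) to 2-iodo-3-methylbut-2-en-1-ol F2 and brominated (CBr4, PPh3) to 1-bromo-2-iodo-3-methylbut-2-ene F3. Enolate 8, made from 6 as in step 5, would be alkylated with F3 to the iodoalkenyl ketone F4. The operations of steps 6 to 9 would then lead through the enol ether F5, the aldehyde F6, the allylic alcohol F7 and the silyl ether F8 to the iodo aldehyde F9; the tetrasubstituted iodoalkene should survive the osmylation. CrCl2 with catalytic NiCl2 in DMSO would then insert into the C–I bond, and the alkenyl species of trivalent chromium would add to the aldehyde to give 16.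

2. Step 5. Alkylation of the copper-bound tetrasubstituted enolate may stall or lose control through proton transfer, O-alkylation or attack syn to the C4 methyl, the last made more likely by the C3 ether lying on the face the electrophile must use. The fallback separates the two events; it sets out from 6 and comes back at 9. The cuprate addition would be run with Me3SiCl and Et3N and the product isolated as trimethyl{[(3R,4R)-4-[(4-methoxybenzyl)oxy]-2,3-dimethylcyclohex-1-en-1-yl]oxy}silane F10. MeLi in THF would then regenerate the copper-free lithium enolate 8 regiospecifically, and this would be alkylated with 7 in the presence of HMPA to give 9.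

3. Step 6. The ylide may act as a base toward the ketone flanked by the quaternary C5 so that olefination stalls, and hydrolysis may leave a mixture of C10 epimers. The fallback homologates through a nitrile; it sets out from 9 and comes back at 11. Van Leusen reductive cyanation (TosMIC, t-BuOK, DME/EtOH) would convert 9 into (2S,3R,4R)-2-(but-2-yn-1-yl)-4-[(4-methoxybenzyl)oxy]-2,3-dimethylcyclohexane-1-carbonitrile F11 as C1 epimers. Reduction with i-Bu2AlH at −78 °C, hydrolysis of the imine and the same K2CO3/MeOH equilibration would give 11.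

**Further compounds**
F1 | step 10 | 2-iodo-3-methylbut-2-enal | CC(C)=C(I)C=O
F2 | step 10 | 2-iodo-3-methylbut-2-en-1-ol | CC(C)=C(I)CO
F3 | step 10 | 1-bromo-2-iodo-3-methylbut-2-ene | CC(C)=C(I)CBr
F4 | step 10 | (2R,3R,4R)-2-(2-iodo-3-methylbut-2-en-1-yl)-4-[(4-methoxybenzyl)oxy]-2,3-dimethylcyclohexan-1-one | COc1ccc(CO[C@@H]2CCC(=O)[C@](C)(CC(I)=C(C)C)[C@H]2C)cc1
F5 | step 10 | 1-({[(1R,2R,3R)-3-(2-iodo-3-methylbut-2-en-1-yl)-4-(methoxymethylidene)-2,3-dimethylcyclohexyl]oxy}methyl)-4-methoxybenzene | COc1ccc(CO[C@@H]2CCC(=COC)[C@](C)(CC(I)=C(C)C)[C@H]2C)cc1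
F6 | step 10 | (1R,2R,3R,4R)-2-(2-iodo-3-methylbut-2-en-1-yl)-4-[(4-methoxybenzyl)oxy]-2,3-dimethylcyclohexane-1-carbaldehyde | COc1ccc(CO[C@@H]2CC[C@@H](C=O)[C@](C)(CC(I)=C(C)C)[C@H]2C)cc1
F7 | step 10 | (1R)-1-[(1R,2R,3R,4R)-2-(2-iodo-3-methylbut-2-en-1-yl)-4-[(4-methoxybenzyl)oxy]-2,3-dimethylcyclohexyl]prop-2-en-1-ol | COc1ccc(CO[C@@H]2CC[C@@H]([C@H](O)C=C)[C@](C)(CC(I)=C(C)C)[C@H]2C)cc1
F8 | step 10 | tert-butyl({(1R)-1-[(1R,2R,3R,4R)-2-(2-iodo-3-methylbut-2-en-1-yl)-4-[(4-methoxybenzyl)oxy]-2,3-dimethylcyclohexyl]prop-2-en-1-yl}oxy)dimethylsilane | COc1ccc(CO[C@@H]2CC[C@@H]([C@H](O[Si](C)(C)C(C)(C)C)C=C)[C@](C)(CC(I)=C(C)C)[C@H]2C)cc1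
F9 | step 10 | (2S)-2-[(tert-butyldimethylsilyl)oxy]-2-[(1R,2R,3R,4R)-2-(2-iodo-3-methylbut-2-en-1-yl)-4-[(4-methoxybenzyl)oxy]-2,3-dimethylcyclohexyl]acetaldehyde | COc1ccc(CO[C@@H]2CC[C@@H]([C@H](O[Si](C)(C)C(C)(C)C)C=O)[C@](C)(CC(I)=C(C)C)[C@H]2C)cc1
F10 | step 5 | trimethyl{[(3R,4R)-4-[(4-methoxybenzyl)oxy]-2,3-dimethylcyclohex-1-en-1-yl]oxy}silane | COc1ccc(CO[C@@H]2CCC(O[Si](C)(C)C)=C(C)[C@H]2C)cc1
F11 | step 6 | (2S,3R,4R)-2-(but-2-yn-1-yl)-4-[(4-methoxybenzyl)oxy]-2,3-dimethylcyclohexane-1-carbonitrile (C1 epimers) | COc1ccc(CO[C@@H]2CCC(C#N)[C@](C)(CC#CC)[C@H]2C)cc1
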